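## Retrosynthetic overview
1. The last bonds made are the two ester C–O bonds. A double Mitsunobu reaction (inversion at C6) joins an enantiopure O,O′-dibenzyl hetero-α-truxillic diacid to two equivalents of 6-epi-incarvilline, and the benzyl groups come off at the very end.
2. 6-epi-Incarvilline ⇐ ketone ⇐ bicyclic enone ⇐ intramolecular aldol condensation of a 1,4-diketone ⇐ Nef reaction ⇐ key intermolecular Michael addition of the pyrrolidine enamine of 1,3-dimethylpiperidin-4-one to (E)-2-nitrobut-2-ene. This forms the C7–C7a bond and puts all 11 carbons in place. The alcohol is resolved as its camphanate.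
3. Diacid ⇐ cis-cyclobutane-1,3-dicarboxylate (from methyl coumalate) by two amide-directed C–H arylations with an epimerisation in between, so the aryl groups end trans. It is resolved as an Evans imide.
4. Ring order: the piperidine is bought and the cyclopentane is closed by the aldol step. The cyclobutane comes from a 4π-electrocyclisation and hydrogenation. No ring is formed after the fragments are joined.

Assumption: (±) marks a racemate whose SMILES shows the enantiomer that ends up in the target; alkaloid positions follow cyclopenta[c]pyridine numbering (N2, 4-Me, C6–O, 7-Me); Ar1 = 4-(benzyloxy)-3-methoxyphenyl, Ar2 = 4-(benzyloxy)phenyl; cyclobutane "up/down" is seen from the Ar1 face going clockwise C(Ar1)–C(acyl A)–C(Ar2)–C(acyl B).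

## Route

Step 1
Reactants: 1 3-nitrobutan-2-ol (diastereomer mixture)
Product: 2 (E)-2-nitrobut-2-ene
Conditions: phthalic anhydride (1.3 equiv), neat, 150→185 °C, ca. 100 mmHg, product distilled out
Reagents that add atoms: none
Why: Dehydration of a β-nitro alcohol (phthalate half ester, then E1cB elimination) gives the conjugated nitroalkene, which distils off as the more stable E isomer.

Step 2
Reactants: 3 (±)-1,3-dimethylpiperidin-4-one
Product: 4 (±)-1,3-dimethyl-4-(pyrrolidin-1-yl)-1,2,3,6-tetrahydropyridine
Conditions: pyrrolidine (1.5 equiv), p-TsOH (1 mol %), toluene, reflux, Dean–Stark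
Reagents that add atoms: pyrrolidine, C1CCNC1
Why: Stork enamine formation, in which A(1,3) strain between the pyrrolidine ring and the 3-methyl group favours the less substituted C4=C5 enamine, so the unsubstituted α-carbon becomes the nucleophile.

Step 3
Reactants: 4 (±)-1,3-dimethyl-4-(pyrrolidin-1-yl)-1,2,3,6-tetrahydropyridine; 2 (E)-2-nitrobut-2-ene
Product: 6 1,3-dimethyl-5-(3-nitrobutan-2-yl)piperidin-4-one (diastereomer mixture), via iminium nitronate 5 (not isolated)
Conditions: MeCN, −10 °C→rt, 12 h; then AcOH/NaOAc/H2O, rt, 3 h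
Reagents that add atoms: water, O
Why: This is the key intermolecular Michael addition (Stork enamine to nitroalkene), forming the C7–C7a bond and joining the C7N piperidone to the C4 unit; every new stereocentre is α to C=O or NO2, so the mixture is carried on and settled by later equilibration.

Step 4
Reactants: 6 1,3-dimethyl-5-(3-nitrobutan-2-yl)piperidin-4-one
Product: 8 (±)-cis-1,3-dimethyl-5-(3-oxobutan-2-yl)piperidin-4-one (side-chain epimers), via sodium nitronate 7 (not isolated)
Conditions: NaOMe (1.1 equiv), MeOH, 0 °C; then 20 % aq TiCl3 (4.5 equiv), NH4OAc buffer (pH 5–6), rt; basic work-up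
Reagents that add atoms: water, O
Why: In this reductive Nef reaction (McMurry) Ti(III) reduces the nitronate to the imine, which hydrolyses to the ketone without touching the amine, and the two ring centres α to the piperidone carbonyl equilibrate to the cis-3,5-diequatorial arrangement (the later 4-Me/H-7a relation).

Step 5
Reactants: 8 (±)-cis-1,3-dimethyl-5-(3-oxobutan-2-yl)piperidin-4-one
Product: 9 (±)-(4R,7S,7aS)-2,4,7-trimethyl-1,2,3,4,7,7a-hexahydro-6H-cyclopenta[c]pyridin-6-one
Conditions: KOH (0.3 M), EtOH/H2O 4:1, 70 °C, 2 h, N2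
Reagents that add atoms: none
Why: In this intramolecular aldol condensation of a 1,4-diketone only attack of the methyl-ketone enolate on the ring ketone can dehydrate, so all material funnels to the conjugated cyclopentenone; the base keeps H-4 and H-7a cis and places the epimerisable 7-Me trans to C1, and the minor 4-epimer is removed by chromatography.

Step 6
Reactants: 9 (±)-bicyclic enone
Product: 10 (±)-(4R,4aS,7S,7aR)-2,4,7-trimethyloctahydro-6H-cyclopenta[c]pyridin-6-one
Conditions: H2 (1 atm), 10 % Pd/C, EtOH, rt; filter; then K2CO3, MeOH, rt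
Reagents that add atoms: none
Why: Heterogeneous hydrogenation adds H to C4a from the equatorial side of the chair piperidine, which is the face carrying H-4 and H-7a, so the cis-fused ketone forms, and the carbonate treatment secures the convex-face 7-methyl group by enolate equilibration.

Step 7
Reactants: 10 (±)-bicyclic ketone
Product: 11 (±)-6-epi-incarvilline [(±)-(4R,4aS,6S,7S,7aR)-2,4,7-trimethyloctahydro-1H-cyclopenta[c]pyridin-6-ol]
Conditions: NaBH4, MeOH, −20→0 °C
Reagents that add atoms: none
Why: In this diastereoselective hydride reduction the small hydride attacks from the convex face, away from C1 and C4 folded under the ring, which is also the usual trans outcome for 2-methylcyclopentanones, so the OH ends concave and trans to 7-Me.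

Step 8
Reactants: 11 (±)-6-epi-incarvilline
Product: 12 (4R,4aS,6S,7S,7aR)-2,4,7-trimethyloctahydro-1H-cyclopenta[c]pyridin-6-yl (1S,4R)-camphanate
Conditions: (1S)-(−)-camphanic chloride (1.2 equiv), Et3N, DMAP (cat.), CH2Cl2, 0 °C→rt; the two diastereomers separated by chromatography (CH2Cl2/MeOH/NH3) and recrystallisation; assignment by X-ray
Reagents that add atoms: (1S)-(−)-camphanic chloride, CC1(C)[C@@]2(C)CC[C@]1(C(=O)Cl)OC2=O
Why: This is a resolution through covalent diastereomers, in which O-acylation proceeds with retention at C6, the acyl group has no α-H and cannot racemise, and its known configuration serves as internal reference for the absolute assignment.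

Step 9
Reactants: 12 camphanate of 6-epi-incarvilline
Product: 13 6-epi-incarvilline (single enantiomer; 4R,4aS,6S,7S,7aR)
Conditions: K2CO3, MeOH, rt→40 °C
Reagents that add atoms: none
Why: Base-catalysed transesterification (methanolysis) breaks the acyl–O bond only, so no stereocentre of the alcohol is touched.

Step 10
Reactants: 14 guaiacol (2-methoxyphenol)
Product: 15 4-iodo-2-methoxyphenol
Conditions: NaI (1.0 equiv), NaOH (1.0 equiv), aq NaOCl (1.0 equiv, dropwise), MeOH, 0 °C; acidic work-up
Reagents that add atoms: sodium iodide, [Na+].[I-]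
Why: In this electrophilic aromatic iodination by hypoiodite made in situ, the phenolate oxygen is the strongest director and sends iodine para to itself.

Step 11
Reactants: 15 4-iodo-2-methoxyphenol
Product: 16 1-(benzyloxy)-4-iodo-2-methoxybenzene
Conditions: BnBr, K2CO3, DMF, rt
Reagents that add atoms: benzyl bromide, BrCc1ccccc1
Why: Williamson ether synthesis installs a benzyl ether that survives Pd(II)/Ag(I), alkoxide, LiOOH and Mitsunobu conditions and leaves by neutral hydrogenolysis.

Step 12
Reactants: 17 methyl coumalate (methyl 2-oxo-2H-pyran-5-carboxylate)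
Product: 19 cis-3-(methoxycarbonyl)cyclobutane-1-carboxylic acid, via photopyrone 18 (not isolated)
Conditions: hν (450 W medium-pressure Hg lamp, Pyrex), CH2Cl2, 15 °C; then H2 (1 atm), Pt/C, same flask, rt
Reagents that add atoms: none
Why: Photochemical 4π-electrocyclisation of the 2-pyrone gives the bicyclic β-lactone, and hydrogenation from its convex face together with hydrogenolysis of the strained allylic C–O bond leaves the two carboxyl groups cis.

Step 13
Reactants: 19 cis-3-(methoxycarbonyl)cyclobutane-1-carboxylic acid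
Product: 20 methyl cis-3-{[2-(methylsulfanyl)phenyl]carbamoyl}cyclobutane-1-carboxylate
Conditions: EDC·HCl, 2-(methylthio)aniline, CH2Cl2, rt
Reagents that add atoms: 2-(methylthio)aniline, CSc1ccccc1N
Why: Carbodiimide amide coupling installs the N,S-bidentate directing group without disturbing the cis relation.

Step 14
Reactants: 20 cis amide ester; 16 1-(benzyloxy)-4-iodo-2-methoxybenzene
Product: 21 (±)-methyl all-cis-2-Ar1-3-{[2-(methylsulfanyl)phenyl]carbamoyl}cyclobutane-1-carboxylate
Conditions: Pd(OAc)2 (15 mol %), Ag2CO3 (1.0 equiv), PivOH (1.0 equiv), HFIP, 90 °C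
Reagents that add atoms: none
Why: In this amide-directed Pd(II)/Pd(IV) C(sp3)–H arylation the palladacycle can only form with a methylene C–H cis to the amide, so Ar1 enters cis to amide and ester; HFIP/PivOH stops the reaction at monoarylation, and the two enantiotopic CH2 groups give a racemate.

Step 15
Reactants: 21 (±)-all-cis monoaryl amide ester
Product: 22 (±)-methyl 2-Ar1-3-{[2-(methylsulfanyl)phenyl]carbamoyl}cyclobutane-1-carboxylate (ester cis to Ar1; amide trans to Ar1 and to ester)
Conditions: LiOt-Bu (2 equiv), toluene, 50 °C; then AcOH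
Reagents that add atoms: none
Why: Base-mediated epimerisation under reversible lithium alkoxide conditions in a non-polar solvent inverts the chelated amide-bearing carbon, relieves the all-cis strain and leaves the ester-bearing centre as it is.

Step 16
Reactants: 22 (±)-epimerised monoaryl amide ester; 23 1-(benzyloxy)-4-iodobenzene
Product: 24 (±)-methyl 2-Ar1-4-Ar2-3-{[2-(methylsulfanyl)phenyl]carbamoyl}cyclobutane-1-carboxylate (Ar1 up; amide down; Ar2 down; ester up)
Conditions: Pd(OAc)2 (15 mol %), Ag2CO3 (1.5 equiv), PivOH (1.0 equiv), t-BuOH, 80 °C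
Reagents that add atoms: none
Why: In the second directed C–H arylation the only methylene C–H cis to the inverted amide lies on the remaining CH2, so Ar2 enters cis to the amide and trans to Ar1, which gives the α-truxillate pattern.

Step 17
Reactants: 24 (±)-diaryl amide ester
Product: 25 (±)-N-Boc derivative of 24
Conditions: Boc2O (3 equiv), DMAP, MeCN, rt
Reagents that add atoms: di-tert-butyl dicarbonate, CC(C)(C)OC(=O)OC(=O)OC(C)(C)C
Why: N-acylation of the anilide gives a twisted N-acyl carbamate, which activates the otherwise inert amide for mild cleavage.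

Step 18
Reactants: 25 (±)-N-Boc amide ester
Product: 26 (±)-2-Ar2-4-Ar1-3-(methoxycarbonyl)cyclobutane-1-carboxylic acid (Ar1 up; CO2H down; Ar2 down; CO2Me up)
Conditions: LiOH (2 equiv), 30 % H2O2 (8 equiv), THF/H2O 3:1, 0 °C, 2 h; aq Na2SO3; 1 M HCl
Reagents that add atoms: hydrogen peroxide, OO
Why: Hydroperoxide cleavage of an activated amide works because the weakly basic, highly nucleophilic LiOOH attacks the acyl carbonyl at 0 °C, where the hindered methyl ester and the α-stereocentres are untouched.

Step 19
Reactants: 26 (±)-mono acid mono methyl ester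
Product: 28 methyl 2-Ar1-4-Ar2-3-{[(4S)-4-benzyl-2-oxo-1,3-oxazolidin-3-yl]carbonyl}cyclobutane-1-carboxylate (Ar1 up; imide down; Ar2 down; ester up), via acid chloride 27 (not isolated)
Conditions: (COCl)2, DMF (cat.), CH2Cl2, 0 °C→rt, concentrate; then Li salt of (S)-4-benzyloxazolidin-2-one (n-BuLi, THF, −78 °C); the two imides separated on SiO2 and by crystallisation; assignment by X-ray
Reagents that add atoms: (S)-4-benzyloxazolidin-2-one, O=C1N[C@@H](Cc2ccccc2)CO1
Why: This is a resolution through covalent diastereomers (N-acylation of an Evans oxazolidinone), done while the two carboxyl groups are still different, so the enantiomeric cores give clearly different and separable imides.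

Step 20
Reactants: 28 single imide diastereomer
Product: 29 2-Ar1-4-Ar2-cyclobutane-1,3-dicarboxylic acid (single enantiomer; Ar1 up; CO2H down; Ar2 down; CO2H up)
Conditions: LiOH, 30 % H2O2, THF/H2O, 0 °C; aq Na2SO3; then LiOH (10 equiv), THF/MeOH/H2O, 45 °C; 1 M HCl
Reagents that add atoms: hydrogen peroxide, OO; lithium hydroxide, [Li+].[OH-]
Why: LiOOH removes the auxiliary at the exocyclic carbonyl and the following saponification opens the methyl ester, with hydrolysis faster than enolisation so the α-truxillic configuration is kept.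

Step 21
Reactants: 29 enantiopure diacid; 13 6-epi-incarvilline (2.4 equiv)
Product: 30 O,O′-dibenzyl ether of the target (bis-incarvillyl diester)
Conditions: PPh3 (3 equiv), DIAD (3 equiv), THF, 0 °C→rt
Reagents that add atoms: none
Why: In the double Mitsunobu esterification each carboxylate displaces the alkoxyphosphonium group by SN2 with clean inversion (6S→6R), which puts the ester oxygen on the convex face cis to 7-Me, and the acid α-centres are never activated.

Step 22
Reactants: 30 dibenzyl ether
Product: 31 CNP0331906.2 (target)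
Conditions: H2 (1 atm), 10 % Pd/C, MeOH/EtOAc, rt
Reagents that add atoms: none
Why: Neutral hydrogenolysis of the two aryl benzyl ethers frees both phenols without affecting the esters, the tertiary amines or the cyclobutane.

## Compound list
1 | 3-nitrobutan-2-ol (diastereomer mixture) | CC(O)C(C)[N+](=O)[O-] | starting material
2 | (E)-2-nitrobut-2-ene | C/C=C(\C)[N+](=O)[O-] | intermediate
3 | (±)-1,3-dimethylpiperidin-4-one | CC1CN(C)CCC1=O | starting material
4 | (±)-1,3-dimethyl-4-(pyrrolidin-1-yl)-1,2,3,6-tetrahydropyridine | CC1CN(C)CC=C1N1CCCC1 | intermediate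
5 | iminium nitronate zwitterion, Michael adduct before hydrolysis (stereoisomer mixture, not isolated) | CC1CN(C)CC(C(C)C(C)=[N+]([O-])[O-])C1=[N+]1CCCC1 | intermediate
6 | 1,3-dimethyl-5-(3-nitrobutan-2-yl)piperidin-4-one (diastereomer mixture) | CC1CN(C)CC(C(C)C(C)[N+](=O)[O-])C1=O | intermediate
7 | sodium nitronate of 6 (not isolated) | CC1CN(C)CC(C(C)C(C)=[N+]([O-])[O-])C1=O.[Na+] | intermediate
8 | (±)-cis-(3S,5R)-1,3-dimethyl-5-(3-oxobutan-2-yl)piperidin-4-one (side-chain centre unassigned) | CC(=O)C(C)[C@@H]1CN(C)C[C@H](C)C1=O | intermediate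
9 | (±)-(4R,7S,7aS)-2,4,7-trimethyl-1,2,3,4,7,7a-hexahydro-6H-cyclopenta[c]pyridin-6-one | O=C1C=C2[C@@H](CN(C)C[C@@H]2C)[C@@H]1C | intermediate
10 | (±)-(4R,4aS,7S,7aR)-2,4,7-trimethyloctahydro-6H-cyclopenta[c]pyridin-6-one (cis-fused) | O=C1C[C@@H]2[C@@H](CN(C)C[C@@H]2C)[C@@H]1C | intermediate
11 | (±)-6-epi-incarvilline | O[C@H]1C[C@@H]2[C@@H](CN(C)C[C@@H]2C)[C@@H]1C | intermediate
12 | (1S,4R)-camphanate of (4R,4aS,6S,7S,7aR)-6-epi-incarvilline | CC1(C)[C@@]2(C)CC[C@]1(C(=O)O[C@H]3C[C@@H]4[C@@H](CN(C)C[C@@H]4C)[C@@H]3C)OC2=O | intermediate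
13 | 6-epi-incarvilline, single enantiomer (4R,4aS,6S,7S,7aR) | O[C@H]1C[C@@H]2[C@@H](CN(C)C[C@@H]2C)[C@@H]1C | intermediate
14 | guaiacol | COc1ccccc1O | starting material
15 | 4-iodo-2-methoxyphenol | COc1cc(I)ccc1O | intermediate
16 | 1-(benzyloxy)-4-iodo-2-methoxybenzene | COc1cc(I)ccc1OCc1ccccc1 | intermediate
17 | methyl coumalate | COC(=O)C1=COC(=O)C=C1 | starting material
18 | (±)-methyl 3-oxo-2-oxabicyclo[2.2.0]hex-5-ene-6-carboxylate (photopyrone, not isolated) | COC(=O)C1=C[C@@H]2[C@H]1OC2=O | intermediate
19 | cis-3-(methoxycarbonyl)cyclobutane-1-carboxylic acid | C1[C@@H](C(=O)O)C[C@H]1C(=O)OC | intermediate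
20 | methyl cis-3-{[2-(methylsulfanyl)phenyl]carbamoyl}cyclobutane-1-carboxylate | C1[C@@H](C(=O)Nc2ccccc2SC)C[C@H]1C(=O)OC | intermediate
21 | (±)-all-cis monoaryl amide ester (Ar1, amide and ester all up) | COc1cc([C@H]2[C@@H](C(=O)Nc3ccccc3SC)C[C@H]2C(=O)OC)ccc1OCc1ccccc1 | intermediate
22 | (±)-monoaryl amide ester epimerised at the amide carbon (Ar1 up, amide down, ester up) | COc1cc([C@H]2[C@H](C(=O)Nc3ccccc3SC)C[C@H]2C(=O)OC)ccc1OCc1ccccc1 | intermediate
23 | 1-(benzyloxy)-4-iodobenzene | Ic1ccc(OCc2ccccc2)cc1 | starting material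
24 | (±)-diaryl amide ester, α-truxillate configuration (Ar1 up, amide down, Ar2 down, ester up) | COc1cc([C@H]2[C@H](C(=O)Nc3ccccc3SC)[C@H](c3ccc(OCc4ccccc4)cc3)[C@H]2C(=O)OC)ccc1OCc1ccccc1 | intermediate
25 | (±)-N-Boc derivative of 24 | COc1cc([C@H]2[C@H](C(=O)N(C(=O)OC(C)(C)C)c3ccccc3SC)[C@H](c3ccc(OCc4ccccc4)cc3)[C@H]2C(=O)OC)ccc1OCc1ccccc1 | intermediate
26 | (±)-mono acid mono methyl ester (Ar1 up, CO2H down, Ar2 down, CO2Me up) | COc1cc([C@H]2[C@H](C(=O)O)[C@H](c3ccc(OCc4ccccc4)cc3)[C@H]2C(=O)OC)ccc1OCc1ccccc1 | intermediate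
27 | (±)-acid chloride of 26 (not isolated) | COc1cc([C@H]2[C@H](C(=O)Cl)[C@H](c3ccc(OCc4ccccc4)cc3)[C@H]2C(=O)OC)ccc1OCc1ccccc1 | intermediate
28 | (4S)-4-benzyloxazolidinone imide methyl ester, wanted diastereomer | COc1cc([C@H]2[C@H](C(=O)N3[C@@H](Cc4ccccc4)COC3=O)[C@H](c3ccc(OCc4ccccc4)cc3)[C@H]2C(=O)OC)ccc1OCc1ccccc1 | intermediate
29 | enantiopure O,O′-dibenzyl hetero-α-truxillic diacid | COc1cc([C@H]2[C@H](C(=O)O)[C@H](c3ccc(OCc4ccccc4)cc3)[C@H]2C(=O)O)ccc1OCc1ccccc1 | intermediate
30 | O,O′-dibenzyl ether of the target | COc1cc([C@H]2[C@H](C(=O)O[C@@H]3C[C@@H]4[C@@H](CN(C)C[C@@H]4C)[C@@H]3C)[C@H](c3ccc(OCc4ccccc4)cc3)[C@H]2C(=O)O[C@@H]2C[C@@H]3[C@@H](CN(C)C[C@@H]3C)[C@@H]2C)ccc1OCc1ccccc1 | intermediate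
31 | CNP0331906.2 | COc1cc([C@H]2[C@H](C(=O)O[C@@H]3C[C@@H]4[C@@H](CN(C)C[C@@H]4C)[C@@H]3C)[C@H](c3ccc(O)cc3)[C@H]2C(=O)O[C@@H]2C[C@@H]3[C@@H](CN(C)C[C@@H]3C)[C@@H]2C)ccc1O | target

## Step count and risks

Total step count: 22.
Longest linear sequence: 11 steps (17→31 through steps 12–22, and equally 14→31 through steps 10, 11 and 14–22). The alkaloid branch needs 10 steps to reach 31.

**Step 6, face selectivity of the hydrogenation (cis ring fusion, H-4a).** The enone is fairly flat and the 7-methyl group sits on the wanted face.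

**Step 8, separation of the two camphanates.**
- The fallback sets out from 11 and returns at 13, bypassing 12. It is an enzymatic kinetic resolution instead of a covalent auxiliary.
- The conditions are immobilised Candida antarctica lipase B and vinyl acetate in MTBE at 30 °C, run to about 50 % conversion.
- For this trans-2-methylcyclopentanol type the (6R)-enantiomer is acylated faster. It becomes the acetate of ent-6-epi-incarvilline F1.
- The wanted (6S)-alcohol 13 stays unreacted and is separated from the far less polar acetate by chromatography.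

**Step 15, site selectivity of the epimerisation (amide-bearing versus ester-bearing carbon, or both).**
- The fallback sets out from 21 and returns at 22. Acidity, not chelation, decides the site.
- Boc2O/DMAP converts 21 into the N-Boc all-cis amide ester F2. Its N-acyl carbamate α-H is now clearly the most acidic C–H.
- DBU in MeCN at 50 °C equilibrates only this centre, giving the N-Boc amide ester with the acyl group trans to Ar1 F3.
- TFA/CH2Cl2 at 0 °C removes the Boc group and gives 22.

Further compounds
F1 | step 8 | acetate of ent-6-epi-incarvilline | CC(=O)O[C@@H]1C[C@H]2[C@H](CN(C)C[C@H]2C)[C@H]1C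
F2 | step 15 | (±)-N-Boc derivative of 21 (all-cis) | COc1cc([C@H]2[C@@H](C(=O)N(C(=O)OC(C)(C)C)c3ccccc3SC)C[C@H]2C(=O)OC)ccc1OCc1ccccc1
F3 | step 15 | (±)-N-Boc derivative of 22 (acyl group trans to Ar1) | COc1cc([C@H]2[C@H](C(=O)N(C(=O)OC(C)(C)C)c3ccccc3SC)C[C@H]2C(=O)OC)ccc1OCc1ccccc1
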